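## Retrosynthetic overview

1. Locants follow azulene numbering of the bicyclic core (C1 = CMe2, C2 = CHOH, C3 = CH2, C3a = fusion CH, C4 = C=O, C5 = quaternary C, C6 = CHMe, C8a = C–OH). The butenolide is attached last by Negishi coupling of a 2-iodoethyl chain on C5 (from an allyl group) with 4-bromofuran-2(5H)-one. The C2 alcohol comes from a C2 ketone and the trans ring fusion from epimerisation at C3a.
2. Key disconnection: the C3–C3a bond of the five-membered ring, made by intramolecular oxidative coupling of the two enolates of a monocyclic diketone. Enabling feature: C3–C3a is the central bond of a 1,4-dicarbonyl array (C2 ketone in the five-membered ring, C4 ketone in the seven-membered ring), and each carbonyl has a quaternary carbon on its far side (C1, C5), so each can enolise only toward this bond.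
3. The C8a–C1 bond and the tertiary alcohol come from SE2′ addition of a dimethylallenyl indium reagent to the unhindered carbonyl of a cycloheptane-1,3-dione; alkyne hydration then gives the methyl ketone.
4. The seven-membered ring comes from a two-carbon ring expansion (dichloroketene [2+2], dechlorination, retro-aldol) of a cyclopentanone whose two stereocentres (later C5 and C6) are set by asymmetric conjugate addition and enolate allylation.
5. Ring order: sacrificial cyclopentanone → seven-membered ring → five-membered ring (key step).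

Key step: step 8

Assumptions (remarks on the chemistry):
- The ketene cycloadduct 9 is drawn as the cis-fused diastereomer from approach on the allyl-bearing face; the other cis-fused diastereomer gives the same dione 11.
- The ligand enantiomer in step 1 is the one that delivers the 3R centre.
- The trans-fused ring junction of the target is taken to be the thermodynamic configuration at C3a.

## Route

Step 1
Reactants: 1 2-methylcyclopent-2-en-1-one; 2 methylmagnesium bromide; 3 allyl iodide (3-iodoprop-1-ene)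
Product: 5 (2S,3R)-2,3-dimethyl-2-(prop-2-en-1-yl)cyclopentan-1-one, via bromomagnesium enolate 4 (not isolated)
Conditions: MeMgBr, Cu(OTf)2 (3 mol %), chiral hydroxyalkyl-NHC ligand (from its imidazolinium salt, 4 mol %), Et2O, −30 °C; then allyl iodide, DMPU, −30 °C → rt
Reagents that add atoms: methylmagnesium bromide, C[Mg]Br; allyl iodide, C=CCI
Why: Copper-catalysed asymmetric conjugate addition to the α-methyl enone should set the 3R methyl centre under ligand control, and allylation of the resulting tetrasubstituted enolate anti to that methyl should set the 2S quaternary centre (methyls cis).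

Step 2
Reactants: 5 (2S,3R)-2,3-dimethyl-2-(prop-2-en-1-yl)cyclopentan-1-one
Product: 6 trimethyl{[(4R,5S)-4,5-dimethyl-5-(prop-2-en-1-yl)cyclopent-1-en-1-yl]oxy}silane
Conditions: TMSOTf, Et3N, CH2Cl2, 0 °C
Reagents that add atoms: trimethylsilyl trifluoromethanesulfonate, C[Si](C)(C)OS(=O)(=O)C(F)(F)F
Why: Soft enolisation can occur only toward the CH2 side because the other α-carbon is quaternary, so a single silyl enol ether should form.

Step 3
Reactants: 6 trimethyl{[(4R,5S)-4,5-dimethyl-5-(prop-2-en-1-yl)cyclopent-1-en-1-yl]oxy}silane; 7 dichloroacetyl chloride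
Product: 9 (1S,2S,3R,5R)-7,7-dichloro-2,3-dimethyl-2-(prop-2-en-1-yl)-1-[(trimethylsilyl)oxy]bicyclo[3.2.0]heptan-6-one, via dichloroketene 8 (not isolated)
Conditions: Cl2CHCOCl, Et3N (slow addition), hexane, rt
Reagents that add atoms: dichloroacetyl chloride, ClC(Cl)C(=O)Cl
Why: Thermal [2+2] cycloaddition of dichloroketene with the electron-rich silyl enol ether joins the ketene carbonyl carbon to the nucleophilic enol carbon and should give the cis-fused silyloxycyclobutanone, the unactivated allyl alkene not competing under these conditions; the two new stereocentres are erased in step 4.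

Step 4
Reactants: 9 (1S,2S,3R,5R)-7,7-dichloro-2,3-dimethyl-2-(prop-2-en-1-yl)-1-[(trimethylsilyl)oxy]bicyclo[3.2.0]heptan-6-one
Product: 11 (4S,5R)-4,5-dimethyl-4-(prop-2-en-1-yl)cycloheptane-1,3-dione, via dechlorinated silyloxycyclobutanone 10 (not isolated)
Conditions: Zn dust, AcOH, i-PrOH/H2O, 0 °C → rt; then AcOH/H2O (2:1), rt
Reagents that add atoms: none
Why: Zinc reduction removes both α-chlorines, and acid-mediated desilylation then triggers retro-aldol cleavage of the strained ring-fusion bond, a two-carbon ring expansion of the cyclopentanone to the cycloheptane-1,3-dione.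

Step 5
Reactants: 11 (4S,5R)-4,5-dimethyl-4-(prop-2-en-1-yl)cycloheptane-1,3-dione; 12 3-chloro-3-methylbut-1-yne
Product: 14 (2S,3R,6S)-6-hydroxy-2,3-dimethyl-6-(2-methylbut-3-yn-2-yl)-2-(prop-2-en-1-yl)cycloheptan-1-one, via allenylindium dichloride 13 (not isolated)
Conditions: 3-chloro-3-methylbut-1-yne, In powder, NaI (cat.), DMF, rt; aq. NH4Cl work-up
Reagents that add atoms: 3-chloro-3-methylbut-1-yne, CC(C)(Cl)C#C
Why: In this indium-mediated Barbier propargylation the weakly basic allenylindium reagent should tolerate the acidic dione and add by SE2′ through its dimethyl-substituted terminus to C1 (C3 is neopentylic), from the ring face opposite the axial methyl on C4, which should set the 6S carbinol centre.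

Step 6
Reactants: 14 (2S,3R,6S)-6-hydroxy-2,3-dimethyl-6-(2-methylbut-3-yn-2-yl)-2-(prop-2-en-1-yl)cycloheptan-1-one
Product: 15 (2S,3R,6S)-2,3-dimethyl-6-(2-methylbut-3-yn-2-yl)-2-(prop-2-en-1-yl)-6-[(triethylsilyl)oxy]cycloheptan-1-one
Conditions: TESOTf, 2,6-lutidine, CH2Cl2, −78 → 0 °C
Reagents that add atoms: triethylsilyl trifluoromethanesulfonate, CC[Si](CC)(CC)OS(=O)(=O)C(F)(F)F
Why: The silyl triflate with a hindered pyridine base should silylate the congested tertiary alcohol, which keeps the hydroxyl from adding to the alkyne in step 7 and blocks retro-aldol cleavage later.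

Step 7
Reactants: 15 (2S,3R,6S)-2,3-dimethyl-6-(2-methylbut-3-yn-2-yl)-2-(prop-2-en-1-yl)-6-[(triethylsilyl)oxy]cycloheptan-1-one
Product: 16 (2S,3R,6S)-2,3-dimethyl-6-(2-methyl-3-oxobutan-2-yl)-2-(prop-2-en-1-yl)-6-[(triethylsilyl)oxy]cycloheptan-1-one
Conditions: (Ph3P)AuNTf2 (2 mol %), H2O, 1,4-dioxane, 60 °C
Reagents that add atoms: water, O
Why: Gold-catalysed Markovnikov hydration of the terminal alkyne should give the methyl ketone while the isolated allyl alkene stays untouched.

Step 8
Reactants: 16 (2S,3R,6S)-2,3-dimethyl-6-(2-methyl-3-oxobutan-2-yl)-2-(prop-2-en-1-yl)-6-[(triethylsilyl)oxy]cycloheptan-1-one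
Product: 19 (3aR,5S,6R,8aS)-1,1,5,6-tetramethyl-5-(prop-2-en-1-yl)-8a-[(triethylsilyl)oxy]hexahydroazulene-2,4(1H,3H)-dione (cis-fused), via dilithium bis-enolate 17 (not isolated), via iodomethyl ketone lithium enolate 18 (not isolated)
Conditions: LiN(i-Pr)2 (2.3 equiv), THF, −78 → −40 °C; then I2 (1.0 equiv), THF, −78 → 0 °C, high dilution
Reagents that add atoms: none
Why: Double deprotonation gives bis-enolate 17, iodine oxidises it to the iodomethyl ketone enolate 18 (an iodine that lands first on the ring enolate carbon should be passed to the terminal one by enolate–iodide exchange), and the ring enolate carbon then displaces iodide to form the C3–C3a bond, so two enolate carbons of like polarity are joined in one operation. The closest known reaction type is the intramolecular oxidative coupling of diketone and diester bis-enolates with I2, CuCl2 or iron salts to give cyclic 1,4-dicarbonyl compounds. The five-membered ring closes in the 5-(enolexo)-exo-tet mode. The new C3a stereocentre is set by the tether, because the three-atom chain on C8a can reach only the enolate face it already occupies, so the cis-fused diketone is expected and is corrected in step 9. The step needs site selectivity, which the substrate secures because each ketone has a quaternary carbon on one side and can enolise only toward the bond being formed. It also needs ring closure to outrun intermolecular coupling, which high dilution and the activated α-iodo ketone electrophile should secure.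

Step 9
Reactants: 19 (3aR,5S,6R,8aS)-1,1,5,6-tetramethyl-5-(prop-2-en-1-yl)-8a-[(triethylsilyl)oxy]hexahydroazulene-2,4(1H,3H)-dione
Product: 20 (3aS,5S,6R,8aS)-1,1,5,6-tetramethyl-5-(prop-2-en-1-yl)-8a-[(triethylsilyl)oxy]hexahydroazulene-2,4(1H,3H)-dione (trans-fused)
Conditions: DBU (0.5 equiv), toluene, 50 °C
Reagents that add atoms: none
Why: Base-mediated epimerisation at C3a, the only enolisable stereocentre, should give the thermodynamically preferred trans-fused diketone, in which both carbon substituents at the fusion are pseudo-equatorial on the seven-membered ring and the angular oxygen, not C8, takes the doubly gauche position.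

Step 10
Reactants: 20 (3aS,5S,6R,8aS)-1,1,5,6-tetramethyl-5-(prop-2-en-1-yl)-8a-[(triethylsilyl)oxy]hexahydroazulene-2,4(1H,3H)-dione
Product: 22 (2R,3aS,5S,6R,8aS)-2-hydroxy-5-(2-hydroxyethyl)-1,1,5,6-tetramethyl-8a-[(triethylsilyl)oxy]octahydroazulen-4(1H)-one, via keto aldehyde 21 (not isolated)
Conditions: O3, CH2Cl2, −78 °C; Me2S, −78 °C → rt; then NaBH4, MeOH, −40 → 0 °C
Reagents that add atoms: ozone, [O-][O+]=O
Why: Ozonolysis cleaves the terminal alkene to the aldehyde, and NaBH4 should then reduce the aldehyde and the C2 cyclopentanone but not the C4 ketone flanked by a quaternary and a tertiary carbon, hydride adding to C2 anti to the axial silyloxy group to give the 2R alcohol cis to it.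

Step 11
Reactants: 22 (2R,3aS,5S,6R,8aS)-2-hydroxy-5-(2-hydroxyethyl)-1,1,5,6-tetramethyl-8a-[(triethylsilyl)oxy]octahydroazulen-4(1H)-one
Product: 23 (2R,3aS,5S,6R,8aS)-2-hydroxy-5-(2-iodoethyl)-1,1,5,6-tetramethyl-8a-[(triethylsilyl)oxy]octahydroazulen-4(1H)-one
Conditions: I2, PPh3, imidazole, CH2Cl2, 0 °C → rt
Reagents that add atoms: iodine, II
Why: Appel-type iodination should be selective for the primary alcohol (reacting through the open hydroxy ketone form) over the neopentylic secondary alcohol.

Step 12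
Reactants: 23 (2R,3aS,5S,6R,8aS)-2-hydroxy-5-(2-iodoethyl)-1,1,5,6-tetramethyl-8a-[(triethylsilyl)oxy]octahydroazulen-4(1H)-one; 24 4-bromofuran-2(5H)-one
Product: 26 4-{2-[(2R,3aS,5S,6R,8aS)-2-hydroxy-1,1,5,6-tetramethyl-4-oxo-8a-[(triethylsilyl)oxy]decahydroazulen-5-yl]ethyl}furan-2(5H)-one, via alkylzinc iodide 25 (not isolated)
Conditions: Zn dust (activated with Me3SiCl), DMA, rt; then 4-bromofuran-2(5H)-one, Pd2(dba)3 (2.5 mol %), SPhos (10 mol %), THF, rt → 40 °C
Reagents that add atoms: 4-bromofuran-2(5H)-one, BrC1=CC(=O)OC1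
Why: Zinc insertion into the primary iodide followed by Negishi cross-coupling with the β-bromobutenolide should form the C(sp3)–C(sp2) bond at C4 of the furanone, the organozinc tolerating the hindered ketone and the hindered secondary alcohol.

Step 13
Reactants: 26 4-{2-[(2R,3aS,5S,6R,8aS)-2-hydroxy-1,1,5,6-tetramethyl-4-oxo-8a-[(triethylsilyl)oxy]decahydroazulen-5-yl]ethyl}furan-2(5H)-one
Product: 27 4-{2-[(2R,3aS,5S,6R,8aS)-2,8a-dihydroxy-1,1,5,6-tetramethyl-4-oxodecahydroazulen-5-yl]ethyl}furan-2(5H)-one (CNP0077405.1)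
Conditions: HF·pyridine, THF, 0 °C → rt
Reagents that add atoms: none
Why: Fluoride-mediated desilylation under mildly acidic conditions should free the tertiary alcohol without touching the butenolide or epimerising C3a.

## Compound list

1 | 2-methylcyclopent-2-en-1-one | CC1=CCCC1=O | starting material
2 | methylmagnesium bromide | C[Mg]Br | starting material
3 | allyl iodide (3-iodoprop-1-ene) | C=CCI | starting material
4 | bromomagnesium (R)-2,3-dimethylcyclopent-1-en-1-olate | C[C@@H]1CCC(O[Mg]Br)=C1C | intermediate (not isolated)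
5 | (2S,3R)-2,3-dimethyl-2-(prop-2-en-1-yl)cyclopentan-1-one | C[C@@H]1CCC(=O)[C@@]1(C)CC=C | intermediate
6 | trimethyl{[(4R,5S)-4,5-dimethyl-5-(prop-2-en-1-yl)cyclopent-1-en-1-yl]oxy}silane | C[C@@H]1CC=C(O[Si](C)(C)C)[C@@]1(C)CC=C | intermediate
7 | dichloroacetyl chloride | ClC(Cl)C(=O)Cl | starting material
8 | dichloroketene | ClC(Cl)=C=O | intermediate (not isolated)
9 | (1S,2S,3R,5R)-7,7-dichloro-2,3-dimethyl-2-(prop-2-en-1-yl)-1-[(trimethylsilyl)oxy]bicyclo[3.2.0]heptan-6-one | C[C@@H]1C[C@H]2C(=O)C(Cl)(Cl)[C@@]2(O[Si](C)(C)C)[C@@]1(C)CC=C | intermediate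
10 | (1S,2S,3R,5R)-2,3-dimethyl-2-(prop-2-en-1-yl)-1-[(trimethylsilyl)oxy]bicyclo[3.2.0]heptan-6-one | C[C@@H]1C[C@H]2C(=O)C[C@@]2(O[Si](C)(C)C)[C@@]1(C)CC=C | intermediate (not isolated)
11 | (4S,5R)-4,5-dimethyl-4-(prop-2-en-1-yl)cycloheptane-1,3-dione | C[C@@H]1CCC(=O)CC(=O)[C@@]1(C)CC=C | intermediate
12 | 3-chloro-3-methylbut-1-yne | CC(C)(Cl)C#C | starting material
13 | (3-methylbuta-1,2-dien-1-yl)indium dichloride | CC(C)=C=C[In](Cl)Cl | intermediate (not isolated)
14 | (2S,3R,6S)-6-hydroxy-2,3-dimethyl-6-(2-methylbut-3-yn-2-yl)-2-(prop-2-en-1-yl)cycloheptan-1-one | C[C@@H]1CC[C@@](O)(C(C)(C)C#C)CC(=O)[C@@]1(C)CC=C | intermediate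
15 | (2S,3R,6S)-2,3-dimethyl-6-(2-methylbut-3-yn-2-yl)-2-(prop-2-en-1-yl)-6-[(triethylsilyl)oxy]cycloheptan-1-one | C[C@@H]1CC[C@@](O[Si](CC)(CC)CC)(C(C)(C)C#C)CC(=O)[C@@]1(C)CC=C | intermediate
16 | (2S,3R,6S)-2,3-dimethyl-6-(2-methyl-3-oxobutan-2-yl)-2-(prop-2-en-1-yl)-6-[(triethylsilyl)oxy]cycloheptan-1-one | C[C@@H]1CC[C@@](O[Si](CC)(CC)CC)(C(C)(C)C(C)=O)CC(=O)[C@@]1(C)CC=C | intermediate
17 | dilithium bis-enolate of 16 (ring enolate toward the ring CH2 next to the carbinol carbon; terminal enolate of the methyl ketone) | C[C@@H]1CC[C@@](O[Si](CC)(CC)CC)(C(C)(C)C(=C)O[Li])C=C(O[Li])[C@@]1(C)CC=C | intermediate (not isolated)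
18 | lithium ring enolate of the iodomethyl ketone derived from 16 | C[C@@H]1CC[C@@](O[Si](CC)(CC)CC)(C(C)(C)C(=O)CI)C=C(O[Li])[C@@]1(C)CC=C | intermediate (not isolated)
19 | (3aR,5S,6R,8aS)-1,1,5,6-tetramethyl-5-(prop-2-en-1-yl)-8a-[(triethylsilyl)oxy]hexahydroazulene-2,4(1H,3H)-dione (cis-fused) | C[C@@H]1CC[C@]2(O[Si](CC)(CC)CC)[C@@H](CC(=O)C2(C)C)C(=O)[C@@]1(C)CC=C | intermediate
20 | (3aS,5S,6R,8aS)-1,1,5,6-tetramethyl-5-(prop-2-en-1-yl)-8a-[(triethylsilyl)oxy]hexahydroazulene-2,4(1H,3H)-dione (trans-fused) | C[C@@H]1CC[C@]2(O[Si](CC)(CC)CC)[C@H](CC(=O)C2(C)C)C(=O)[C@@]1(C)CC=C | intermediate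
21 | 2-[(3aS,5S,6R,8aS)-1,1,5,6-tetramethyl-2,4-dioxo-8a-[(triethylsilyl)oxy]decahydroazulen-5-yl]acetaldehyde | C[C@@H]1CC[C@]2(O[Si](CC)(CC)CC)[C@H](CC(=O)C2(C)C)C(=O)[C@@]1(C)CC=O | intermediate (not isolated)
22 | (2R,3aS,5S,6R,8aS)-2-hydroxy-5-(2-hydroxyethyl)-1,1,5,6-tetramethyl-8a-[(triethylsilyl)oxy]octahydroazulen-4(1H)-one | C[C@@H]1CC[C@]2(O[Si](CC)(CC)CC)[C@H](C[C@@H](O)C2(C)C)C(=O)[C@@]1(C)CCO | intermediate
23 | (2R,3aS,5S,6R,8aS)-2-hydroxy-5-(2-iodoethyl)-1,1,5,6-tetramethyl-8a-[(triethylsilyl)oxy]octahydroazulen-4(1H)-one | C[C@@H]1CC[C@]2(O[Si](CC)(CC)CC)[C@H](C[C@@H](O)C2(C)C)C(=O)[C@@]1(C)CCI | intermediate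
24 | 4-bromofuran-2(5H)-one | BrC1=CC(=O)OC1 | starting material
25 | {2-[(2R,3aS,5S,6R,8aS)-2-hydroxy-1,1,5,6-tetramethyl-4-oxo-8a-[(triethylsilyl)oxy]decahydroazulen-5-yl]ethyl}zinc iodide | C[C@@H]1CC[C@]2(O[Si](CC)(CC)CC)[C@H](C[C@@H](O)C2(C)C)C(=O)[C@@]1(C)CC[Zn]I | intermediate (not isolated)
26 | 4-{2-[(2R,3aS,5S,6R,8aS)-2-hydroxy-1,1,5,6-tetramethyl-4-oxo-8a-[(triethylsilyl)oxy]decahydroazulen-5-yl]ethyl}furan-2(5H)-one | C[C@@H]1CC[C@]2(O[Si](CC)(CC)CC)[C@H](C[C@@H](O)C2(C)C)C(=O)[C@@]1(C)CCC1=CC(=O)OC1 | intermediate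
27 | 4-{2-[(2R,3aS,5S,6R,8aS)-2,8a-dihydroxy-1,1,5,6-tetramethyl-4-oxodecahydroazulen-5-yl]ethyl}furan-2(5H)-one (CNP0077405.1) | C[C@@H]1CC[C@]2(O)[C@H](C[C@@H](O)C2(C)C)C(=O)[C@@]1(C)CCC1=CC(=O)OC1 | target

## Step count and risks

Total step count: 13. Longest linear sequence: 13 steps (from 1).

Three steps most likely to fail:

1. Step 8 (key step). What may go wrong: incomplete second deprotonation at the hindered ring methylene, loss of the β-silyloxy group from the ring enolate by elimination, or intermolecular coupling and over-iodination in place of ring closure. Fallback (stepwise halogenation and enolate alkylation, which sets out from 16 and comes back at 19): 16 is deprotonated kinetically at the methyl ketone with LiN(i-Pr)2 (1.05 equiv, THF, −78 °C) and trapped with Me3SiCl to give the terminal trimethylsilyl enol ether F1. NBS (THF, −78 °C) converts it into the bromomethyl ketone F2. KOt-Bu (THF, −40 → 0 °C) then closes the ring by intramolecular alkylation of the ring enolate in the same 5-(enolexo)-exo-tet mode to give 19.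

2. Step 5. What may go wrong: poor or reversed facial selectivity in the addition to the ring carbonyl, so that the C6 epimer of the adduct predominates. Fallback (oxygen is delivered to the accessible face in place of carbon; it sets out from 11 and comes back at 14): the Barbier addition is run as in step 5 and the adduct is taken on as the mixture of 14 and its C6 epimer, (2S,3R,6R)-6-hydroxy-2,3-dimethyl-6-(2-methylbut-3-yn-2-yl)-2-(prop-2-en-1-yl)cycloheptan-1-one F3. Both epimers are dehydrated (p-TsOH·H2O, toluene, 80 °C) to the same conjugated enone F4. Nucleophilic epoxidation (H2O2, NaOH, MeOH, 0 °C) on the ring face that proved more accessible in the addition should then give the epoxy ketone F5 with the oxirane oxygen on the face of the two methyl groups. Reductive opening of the α,β-epoxy ketone (SmI2, THF/MeOH, −90 °C) returns the β-hydroxy ketone 14 with the carbinol configuration reversed relative to the failed addition.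

3. Step 9. What may go wrong: the equilibrium may not reach or not favour the trans-fused epimer, or the silyloxy group may be lost by β-elimination during prolonged base treatment. Fallback (kinetic in place of thermodynamic control; it sets out from 19 and comes back at 20): 19 is converted with KN(SiMe3)2 (2.5 equiv, THF, −78 °C) into the dipotassium bis-enolate F6 and quenched at −78 °C with AcOH. Protonation at C3a on the face opposite the bulky angular silyloxy group should give the trans-fused diketone 20.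

Further compounds
F1 | step 8 | (2S,3R,6S)-2,3-dimethyl-6-{2-methyl-3-[(trimethylsilyl)oxy]but-3-en-2-yl}-2-(prop-2-en-1-yl)-6-[(triethylsilyl)oxy]cycloheptan-1-one | C[C@@H]1CC[C@@](O[Si](CC)(CC)CC)(C(C)(C)C(=C)O[Si](C)(C)C)CC(=O)[C@@]1(C)CC=C
F2 | step 8 | (2S,3R,6S)-6-(4-bromo-2-methyl-3-oxobutan-2-yl)-2,3-dimethyl-2-(prop-2-en-1-yl)-6-[(triethylsilyl)oxy]cycloheptan-1-one | C[C@@H]1CC[C@@](O[Si](CC)(CC)CC)(C(C)(C)C(=O)CBr)CC(=O)[C@@]1(C)CC=C
F3 | step 5 | (2S,3R,6R)-6-hydroxy-2,3-dimethyl-6-(2-methylbut-3-yn-2-yl)-2-(prop-2-en-1-yl)cycloheptan-1-one | C[C@@H]1CC[C@](O)(C(C)(C)C#C)CC(=O)[C@@]1(C)CC=C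
F4 | step 5 | (6R,7S)-6,7-dimethyl-3-(2-methylbut-3-yn-2-yl)-7-(prop-2-en-1-yl)cyclohept-2-en-1-one | C[C@@H]1CCC(C(C)(C)C#C)=CC(=O)[C@@]1(C)CC=C
F5 | step 5 | (1S,3S,4R,7R)-3,4-dimethyl-7-(2-methylbut-3-yn-2-yl)-3-(prop-2-en-1-yl)-8-oxabicyclo[5.1.0]octan-2-one | C[C@@H]1CC[C@]2(C(C)(C)C#C)O[C@@H]2C(=O)[C@@]1(C)CC=C
F6 | step 9 | dipotassium bis-enolate of 19 (enolates at C3a=C4 and C2=C3) | C[C@@H]1CC[C@]2(O[Si](CC)(CC)CC)C(C=C(O[K])C2(C)C)=C(O[K])[C@@]1(C)CC=C
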